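**Retrosynthetic overview**
- Last C–C bond: C(sp3)–C(sp2) Negishi union of a stereodefined iodoethyl cyclohexane fragment with 3-bromo-6-(furan-3-yl)-4-methylpyran-2-one. Only acid deprotection/lactonisation and ketone→enone dehydrogenation follow.
- Pyranone: 6-endo lactonisation of a 2-bromo-2-en-4-ynoic acid, made by β-selective Sonogashira coupling of an (E)-2,3-dibromobutenoate with 3-ethynylfuran.
- Core: both quaternary stereocentres come from an NHC-catalysed desymmetrising intramolecular benzoin of a prochiral 2,2-disubstituted cyclohexane-1,3-dione. Ozonolysis of the cyclopentanone enol ether then gives the C-7a carboxyl and the C2 side chain (cis), leaving the CH2O arm cis to OH.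
- Ring order: cyclohexane and furan purchased → temporary cyclopentanone (benzoin, later cleaved) → pyranone (separate branch) → trans-fused γ-lactone after the union → enone last.

Assumption: the SMILES is read literally, i.e. (3aR,7aR) with the γ-lactone trans-fused (7a-OH anti to the C-3a side chain).

TBS = tert-butyldimethylsilyl, TES = triethylsilyl, BTSE = 1,2-bis(trimethylsiloxy)ethane, MPO = 4-methoxypyridine N-oxide.

**Pyranone branch**

Step 1
Reactants: 1 but-2-ynoic acid
Product: 2 (E)-2,3-dibromobut-2-enoic acid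
Conditions: Br2, MeOH, −10 °C
Reagents that add atoms: bromine, BrBr
Why: Electrophilic anti-addition of Br2 to the alkyne through a bromonium ion gives the trans (E) dibromide, with C3–Br cis to CO2H.

Step 2
Reactants: 2 (E)-2,3-dibromobut-2-enoic acid
Product: 3 methyl (E)-2,3-dibromobut-2-enoate
Conditions: MeI, K2CO3, DMF, rt
Reagents that add atoms: iodomethane, CI
Why: SN2 O-alkylation of the carboxylate masks the acid so the later Pd/Cu coupling cannot cyclise prematurely, and leaves the alkene geometry untouched.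

Step 3
Reactants: 4 3-bromofuran; 5 ethynyltrimethylsilane
Product: 6 3-[(trimethylsilyl)ethynyl]furan
Conditions: PdCl2(PPh3)2 (3 mol%), CuI (5 mol%), i-Pr2NH, 60 °C
Reagents that add atoms: none
Why: Sonogashira coupling of the heteroaryl bromide with the silyl-capped alkyne.

Step 4
Reactants: 6 3-[(trimethylsilyl)ethynyl]furan
Product: 7 3-ethynylfuran
Conditions: K2CO3 (cat.), MeOH, 0 °C → rt (volatile; used as a solution)
Reagents that add atoms: none
Why: Methanolysis of the C(sp)–Si bond (protodesilylation) frees the terminal alkyne.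

Step 5
Reactants: 3 methyl (E)-2,3-dibromobut-2-enoate; 7 3-ethynylfuran
Product: 8 methyl (E)-2-bromo-5-(furan-3-yl)-3-methylpent-2-en-4-ynoate (ester cis to the alkyne)
Conditions: Pd(PPh3)4 (5 mol%), CuI (10 mol%), Et3N, MeCN, rt
Reagents that add atoms: none
Why: Sonogashira coupling in which oxidative addition is faster at the β C–Br (vinylogous acyl bromide) than at the α C–Br and proceeds with retention, so the alkyne ends up cis to the ester.

Step 6
Reactants: 8 methyl (E)-2-bromo-5-(furan-3-yl)-3-methylpent-2-en-4-ynoate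
Product: 9 (E)-2-bromo-5-(furan-3-yl)-3-methylpent-2-en-4-ynoic acid
Conditions: LiOH, THF/H2O, 0 °C; then dil. HCl
Reagents that add atoms: lithium hydroxide, [Li+].[OH-]
Why: Mild saponification (acyl–oxygen cleavage) leaves the vinyl bromide, enyne and furan intact.

Step 7
Reactants: 9 (E)-2-bromo-5-(furan-3-yl)-3-methylpent-2-en-4-ynoic acid
Product: 10 3-bromo-6-(furan-3-yl)-4-methyl-2H-pyran-2-one
Conditions: ZnBr2 (20 mol%), THF, rt
Reagents that add atoms: none
Why: Lewis-acid-promoted 6-endo-dig lactonisation of the (Z)-enynoic acid, favoured over 5-exo because the furyl group stabilises positive charge at the attacked alkyne carbon.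

**Core branch**

Step 8
Reactants: 11 cyclohexane-1,3-dione; 12 allyl bromide
Product: 13 2-allylcyclohexane-1,3-dione
Conditions: KOH, H2O, Cu powder (cat.), rt
Reagents that add atoms: none
Why: C-alkylation of the dione enolate with a soft allylic halide in water.

Step 9
Reactants: 13 2-allylcyclohexane-1,3-dione; 14 formaldehyde
Product: 15 2-allyl-2-(hydroxymethyl)cyclohexane-1,3-dione
Conditions: 37% aq. HCHO, Et3N (cat.), THF, 0 °C → rt
Reagents that add atoms: none
Why: Aldol addition of the dione enolate to formaldehyde creates the prochiral quaternary carbon carrying the future lactone CH2O arm.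

Step 10
Reactants: 15 2-allyl-2-(hydroxymethyl)cyclohexane-1,3-dione
Product: 16 2-allyl-2-[(TBS-oxy)methyl]cyclohexane-1,3-dione
Conditions: TBSCl, imidazole, CH2Cl2, 0 °C
Reagents that add atoms: tert-butyldimethylsilyl chloride, CC(C)(C)[Si](C)(C)Cl
Why: Silylation of the primary alcohol shuts down retro-aldol loss of formaldehyde in the later base-mediated steps.

Step 11
Reactants: 16 2-allyl-2-[(TBS-oxy)methyl]cyclohexane-1,3-dione
Product: 17 3-{1-[(TBS-oxy)methyl]-2,6-dioxocyclohexyl}propanal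
Conditions: PdCl2(PhCN)2 (12 mol%), CuCl2·2H2O (12 mol%), AgNO2 (6 mol%), t-BuOH/MeNO2 15:1, O2 (1 atm), rt
Reagents that add atoms: dioxygen, O=O
Why: Nitrite-modified (aldehyde-selective) Wacker oxidation delivers oxygen to the terminal carbon of the alkene.

Step 12
Reactants: 17 3-{1-[(TBS-oxy)methyl]-2,6-dioxocyclohexyl}propanal
Product: 18 (3aR,7aR)-3a-[(TBS-oxy)methyl]-7a-hydroxyhexahydro-1H-indene-1,4(2H)-dione (cis-fused)
Conditions: aminoindanol-derived N-C6F5 triazolium tetrafluoroborate (10 mol%, antipode chosen for the (3aR,7aR) ketol), Et3N (10 mol%), CH2Cl2, rt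
Reagents that add atoms: none
Why: NHC-catalysed intramolecular crossed benzoin desymmetrises the two enantiotopic ketones; the chiral Breslow intermediate picks one carbonyl and the five-membered ring must close cis, so both quaternary centres are set at once with the new C=O cis to the tether and OH cis to the CH2OTBS arm.

Step 13
Reactants: 18 (3aR,7aR)-3a-[(TBS-oxy)methyl]-7a-hydroxyhexahydro-1H-indene-1,4(2H)-dione
Product: 19 (3a'R,7a'R)-3a'-[(TBS-oxy)methyl]-7a'-hydroxyhexahydrospiro[1,3-dioxolane-2,4'-inden]-1'(2'H)-one (C-4 ethylene ketal of 18)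
Conditions: BTSE, TMSOTf (5 mol%), CH2Cl2, −78 → −20 °C; pyridine; then K2CO3, MeOH, 0 °C (cleaves any tertiary O-TMS)
Reagents that add atoms: 1,2-bis(trimethylsiloxy)ethane, C[Si](C)(C)OCCO[Si](C)(C)C
Why: Noyori ketalisation selects the cyclohexanone because the cyclopentanone is deactivated by its α-oxygen substituent and by ring strain on rehybridisation (as in 3-keto versus 17-keto steroids).

Step 14
Reactants: 19 the C-4 ethylene ketal
Product: 20 (3a'R,7a'R)-3a'-[(TBS-oxy)methyl]-1',7a'-bis(TES-oxy)-3',3a',5',6',7',7a'-hexahydrospiro[1,3-dioxolane-2,4'-indene] (TES enol ether and tertiary TES ether)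
Conditions: TESOTf (3 equiv), Et3N (5 equiv), CH2Cl2, 0 °C → rt
Reagents that add atoms: triethylsilyl triflate, CC[Si](CC)(CC)OS(=O)(=O)C(F)(F)F
Why: Soft enolisation can only go toward the ring CH2 because the other α-carbon is quaternary, and the tertiary alcohol is capped in the same operation.

Step 15
Reactants: 20 the bis-TES compound
Product: 22 (6R,7R)-6-[(TBS-oxy)methyl]-6-(2-oxoethyl)-7-(TES-oxy)-1,4-dioxaspiro[4.5]decane-7-carboxylic acid, via triethylsilyl ester 21 (not isolated)
Conditions: O3, CH2Cl2, −78 °C; Me2S, −78 °C → rt; pH 4 aqueous work-up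
Reagents that add atoms: ozone, [O-][O+]=O
Why: Ozonolysis of the electron-rich silyl enol ether cuts the cyclopentene so the oxygenated carbon becomes the carboxyl on C-7 and the CH carbon becomes the aldehyde of the two-carbon arm, with no bond to a stereocentre broken.

Step 16
Reactants: 22 the acid aldehyde
Product: 23 methyl (6R,7R)-6-[(TBS-oxy)methyl]-6-(2-oxoethyl)-7-(TES-oxy)-1,4-dioxaspiro[4.5]decane-7-carboxylate
Conditions: TMSCHN2, PhMe/MeOH 4:1, 0 °C
Reagents that add atoms: (trimethylsilyl)diazomethane, C[Si](C)(C)C=[N+]=[N-]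
Why: Diazoalkane O-methylation gives the open-chain methyl ester and leaves the aldehyde untouched.

Step 17
Reactants: 23 the ester aldehyde
Product: 24 methyl (6R,7R)-6-[(TBS-oxy)methyl]-6-(2-hydroxyethyl)-7-(TES-oxy)-1,4-dioxaspiro[4.5]decane-7-carboxylate
Conditions: NaBH4, MeOH/THF, −40 °C; AcOH quench
Reagents that add atoms: none
Why: Borohydride reduces the aldehyde chemoselectively, and the cold acidic quench keeps the new alcohol from closing onto the hindered neopentyl ester.

Step 18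
Reactants: 24 the primary alcohol
Product: 25 methyl (6R,7R)-6-[(TBS-oxy)methyl]-6-(2-iodoethyl)-7-(TES-oxy)-1,4-dioxaspiro[4.5]decane-7-carboxylate
Conditions: PPh3, I2, imidazole, CH2Cl2, 0 °C → rt
Reagents that add atoms: iodine, II
Why: Appel iodination of the unhindered primary alcohol by SN2 on the alkoxyphosphonium ion.

**Union and completion**

Step 19
Reactants: 25 the iodide; 10 3-bromo-6-(furan-3-yl)-4-methyl-2H-pyran-2-one
Product: 27 methyl (6R,7R)-6-[(TBS-oxy)methyl]-6-{2-[6-(furan-3-yl)-4-methyl-2-oxo-2H-pyran-3-yl]ethyl}-7-(TES-oxy)-1,4-dioxaspiro[4.5]decane-7-carboxylate, via alkylzinc iodide 26 (not isolated)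
Conditions: Zn dust (TMSCl/BrCH2CH2Br-activated), LiCl, THF, 40 °C; then 10, Pd(OAc)2 (5 mol%), SPhos (10 mol%), THF, 50 °C
Reagents that add atoms: none
Why: Zinc insertion gives a primary alkylzinc that tolerates the ester, ketal and silyl ethers, and Negishi coupling at the electron-poor C3–Br of the pyranone forms the sp3–sp2 bond; the ring carries no alkene or ketone at this stage, so radical or anionic cyclisation of the side chain is excluded.

Step 20
Reactants: 27 the coupled ester
Product: 29 (3aR,7aR)-3a-{2-[6-(furan-3-yl)-4-methyl-2-oxo-2H-pyran-3-yl]ethyl}-7a-hydroxyhexahydro-2-benzofuran-1,4-dione (trans-fused), via hydroxy ester 28 (not isolated)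
Conditions: 2 M aq. HCl/THF 1:2, 40 °C; then TsOH (cat.), PhMe, 60 °C
Reagents that add atoms: water, O
Why: Acid removes both silyl ethers and the dioxolane, and the freed neopentyl CH2OH, the only hydroxyl able to reach the ester, closes in a pantolactone-type lactonisation to the trans-fused γ-lactone with both stereocentres untouched.

Step 21
Reactants: 29 the saturated keto lactone
Product: 30 (3aR,7aR)-3a-{2-[6-(furan-3-yl)-4-methyl-2-oxo-2H-pyran-3-yl]ethyl}-7a-hydroxy-3a,7a-dihydro-2-benzofuran-1,4(3H,7H)-dione (target)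
Conditions: IBX·MPO (2.5 equiv), DMSO, 25–40 °C
Reagents that add atoms: none
Why: IBX dehydrogenation of the ketone can only enolise toward C-5 and cannot over-oxidise because both neighbouring ring carbons beyond the new alkene are blocked, giving the C5=C6 enone.

**Compound list**
1 | but-2-ynoic acid | CC#CC(=O)O | starting material
2 | (E)-2,3-dibromobut-2-enoic acid | OC(=O)/C(Br)=C(C)\Br | intermediate
3 | methyl (E)-2,3-dibromobut-2-enoate | COC(=O)/C(Br)=C(C)\Br | intermediate
4 | 3-bromofuran | Brc1ccoc1 | starting material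
5 | ethynyltrimethylsilane | C#C[Si](C)(C)C | starting material
6 | 3-[(trimethylsilyl)ethynyl]furan | C[Si](C)(C)C#Cc1ccoc1 | intermediate
7 | 3-ethynylfuran | C#Cc1ccoc1 | intermediate
8 | methyl (E)-2-bromo-5-(furan-3-yl)-3-methylpent-2-en-4-ynoate | COC(=O)/C(Br)=C(C)\C#Cc1ccoc1 | intermediate
9 | (E)-2-bromo-5-(furan-3-yl)-3-methylpent-2-en-4-ynoic acid | OC(=O)/C(Br)=C(C)\C#Cc1ccoc1 | intermediate
10 | 3-bromo-6-(furan-3-yl)-4-methyl-2H-pyran-2-one | Cc1cc(-c2ccoc2)oc(=O)c1Br | intermediate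
11 | cyclohexane-1,3-dione | O=C1CCCC(=O)C1 | starting material
12 | allyl bromide | C=CCBr | starting material
13 | 2-allylcyclohexane-1,3-dione | C=CCC1C(=O)CCCC1=O | intermediate
14 | formaldehyde | C=O | starting material
15 | 2-allyl-2-(hydroxymethyl)cyclohexane-1,3-dione | C=CCC1(CO)C(=O)CCCC1=O | intermediate
16 | 2-allyl-2-[(TBS-oxy)methyl]cyclohexane-1,3-dione | C=CCC1(CO[Si](C)(C)C(C)(C)C)C(=O)CCCC1=O | intermediate
17 | 3-{1-[(TBS-oxy)methyl]-2,6-dioxocyclohexyl}propanal | O=CCCC1(CO[Si](C)(C)C(C)(C)C)C(=O)CCCC1=O | intermediate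
18 | (3aR,7aR)-3a-[(TBS-oxy)methyl]-7a-hydroxyhexahydro-1H-indene-1,4(2H)-dione | O=C1CC[C@@]2(C(=O)CCC[C@]12O)CO[Si](C)(C)C(C)(C)C | intermediate
19 | (3a'R,7a'R)-3a'-[(TBS-oxy)methyl]-7a'-hydroxyhexahydrospiro[1,3-dioxolane-2,4'-inden]-1'(2'H)-one | O=C1CC[C@@]2(C3(OCCO3)CCC[C@]12O)CO[Si](C)(C)C(C)(C)C | intermediate
20 | (3a'R,7a'R)-3a'-[(TBS-oxy)methyl]-1',7a'-bis(TES-oxy)-3',3a',5',6',7',7a'-hexahydrospiro[1,3-dioxolane-2,4'-indene] | CC[Si](CC)(CC)OC1=CC[C@@]2(C3(OCCO3)CCC[C@]12O[Si](CC)(CC)CC)CO[Si](C)(C)C(C)(C)C | intermediate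
21 | triethylsilyl (6R,7R)-6-[(TBS-oxy)methyl]-6-(2-oxoethyl)-7-(TES-oxy)-1,4-dioxaspiro[4.5]decane-7-carboxylate | O=CC[C@]1(CO[Si](C)(C)C(C)(C)C)C2(OCCO2)CCC[C@]1(O[Si](CC)(CC)CC)C(=O)O[Si](CC)(CC)CC | intermediate
22 | (6R,7R)-6-[(TBS-oxy)methyl]-6-(2-oxoethyl)-7-(TES-oxy)-1,4-dioxaspiro[4.5]decane-7-carboxylic acid | O=CC[C@]1(CO[Si](C)(C)C(C)(C)C)C2(OCCO2)CCC[C@]1(O[Si](CC)(CC)CC)C(=O)O | intermediate
23 | methyl (6R,7R)-6-[(TBS-oxy)methyl]-6-(2-oxoethyl)-7-(TES-oxy)-1,4-dioxaspiro[4.5]decane-7-carboxylate | O=CC[C@]1(CO[Si](C)(C)C(C)(C)C)C2(OCCO2)CCC[C@]1(O[Si](CC)(CC)CC)C(=O)OC | intermediate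
24 | methyl (6R,7R)-6-[(TBS-oxy)methyl]-6-(2-hydroxyethyl)-7-(TES-oxy)-1,4-dioxaspiro[4.5]decane-7-carboxylate | OCC[C@]1(CO[Si](C)(C)C(C)(C)C)C2(OCCO2)CCC[C@]1(O[Si](CC)(CC)CC)C(=O)OC | intermediate
25 | methyl (6R,7R)-6-[(TBS-oxy)methyl]-6-(2-iodoethyl)-7-(TES-oxy)-1,4-dioxaspiro[4.5]decane-7-carboxylate | ICC[C@]1(CO[Si](C)(C)C(C)(C)C)C2(OCCO2)CCC[C@]1(O[Si](CC)(CC)CC)C(=O)OC | intermediate
26 | iodo{2-[(6R,7R)-6-[(TBS-oxy)methyl]-7-(methoxycarbonyl)-7-(TES-oxy)-1,4-dioxaspiro[4.5]decan-6-yl]ethyl}zinc | I[Zn]CC[C@]1(CO[Si](C)(C)C(C)(C)C)C2(OCCO2)CCC[C@]1(O[Si](CC)(CC)CC)C(=O)OC | intermediate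
27 | methyl (6R,7R)-6-[(TBS-oxy)methyl]-6-{2-[6-(furan-3-yl)-4-methyl-2-oxo-2H-pyran-3-yl]ethyl}-7-(TES-oxy)-1,4-dioxaspiro[4.5]decane-7-carboxylate | Cc1cc(-c2ccoc2)oc(=O)c1CC[C@]1(CO[Si](C)(C)C(C)(C)C)C2(OCCO2)CCC[C@]1(O[Si](CC)(CC)CC)C(=O)OC | intermediate
28 | methyl (1R,2R)-2-{2-[6-(furan-3-yl)-4-methyl-2-oxo-2H-pyran-3-yl]ethyl}-1-hydroxy-2-(hydroxymethyl)-3-oxocyclohexane-1-carboxylate | Cc1cc(-c2ccoc2)oc(=O)c1CC[C@]1(CO)C(=O)CCC[C@]1(O)C(=O)OC | intermediate
29 | (3aR,7aR)-3a-{2-[6-(furan-3-yl)-4-methyl-2-oxo-2H-pyran-3-yl]ethyl}-7a-hydroxyhexahydro-2-benzofuran-1,4-dione | Cc1cc(-c2ccoc2)oc(=O)c1CC[C@@]12COC(=O)[C@@]1(O)CCCC2=O | intermediate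
30 | (3aR,7aR)-3a-{2-[6-(furan-3-yl)-4-methyl-2-oxo-2H-pyran-3-yl]ethyl}-7a-hydroxy-3a,7a-dihydro-2-benzofuran-1,4(3H,7H)-dione | Cc1cc(-c2ccoc2)oc(=O)c1CC[C@@]12COC(=O)[C@@]1(O)CC=CC2=O | target

**Totals**
Total step count: 21. Longest linear sequence: 14 (steps 8–21, from cyclohexane-1,3-dione).

**Steps most likely to fail, with fallbacks**

Step 11 (aldehyde-selective Wacker). The risk is that the homoallylic diketone reverts to normal Markovnikov selectivity and gives the methyl ketone. The fallback sets out from 16. Iridium-catalysed anti-Markovnikov hydroboration ([Ir(cod)Cl]2/dppe, pinacolborane, CH2Cl2, rt) gives the primary pinacol boronate F1. Oxidation with NaBO3·4H2O in THF/H2O gives the 3-hydroxypropyl dione F2, and Dess–Martin oxidation comes back to the route at aldehyde 17.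

Step 13 (chemoselective ketalisation). The cyclohexanone is flanked by a congested quaternary carbon and may not be differentiated cleanly from the cyclopentanone. The fallback sets out from 18 and takes the ketol carbonyl out of play by reduction instead of relying on ketalisation selectivity. Chelation-controlled reduction with Zn(BH4)2 (Et2O, −20 °C) reduces only the α-hydroxy ketone and gives the 1,7a-diol F3 (drawn as the trans diol; either C-1 epimer serves). The single remaining ketone is then ketalised under the step 13 conditions to give the ketal diol F4, and Dess–Martin oxidation of the secondary carbinol comes back to the route at 19.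

Step 21 (IBX dehydrogenation). The furan and the acidic pyranone methyl group may not tolerate the oxidant, or enolisation of the hindered ketone may be too slow. The fallback sets out from 29 and goes through a preformed enol ether. TMSOTf/Et3N (CH2Cl2, −20 °C) gives the bis-silylated compound F5 (TMS enol ether and tertiary TMS ether). Saegusa–Ito oxidation with Pd(OAc)2 in MeCN at rt gives the enone TMS ether F6, and brief 1 M HCl/THF comes back to the route at target 30.

Further compounds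
F1 | step 11 | 2-[(TBS-oxy)methyl]-2-[3-(4,4,5,5-tetramethyl-1,3,2-dioxaborolan-2-yl)propyl]cyclohexane-1,3-dione | CC1(C)OB(CCCC2(CO[Si](C)(C)C(C)(C)C)C(=O)CCCC2=O)OC1(C)C
F2 | step 11 | 2-[(TBS-oxy)methyl]-2-(3-hydroxypropyl)cyclohexane-1,3-dione | OCCCC1(CO[Si](C)(C)C(C)(C)C)C(=O)CCCC1=O
F3 | step 13 | (1R,3aR,7aR)-3a-[(TBS-oxy)methyl]-1,7a-dihydroxyoctahydro-4H-inden-4-one | O[C@@H]1CC[C@@]2(C(=O)CCC[C@]12O)CO[Si](C)(C)C(C)(C)C
F4 | step 13 | (1'R,3a'R,7a'R)-3a'-[(TBS-oxy)methyl]hexahydrospiro[1,3-dioxolane-2,4'-indene]-1',7a'(1'H)-diol | O[C@@H]1CC[C@@]2(C3(OCCO3)CCC[C@]12O)CO[Si](C)(C)C(C)(C)C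
F5 | step 21 | bis-TMS derivative of 29 (C-4 TMS enol ether, 7a-O-TMS ether) | Cc1cc(-c2ccoc2)oc(=O)c1CC[C@@]12COC(=O)[C@@]1(O[Si](C)(C)C)CCC=C2O[Si](C)(C)C
F6 | step 21 | 7a-O-TMS ether of 30 | Cc1cc(-c2ccoc2)oc(=O)c1CC[C@@]12COC(=O)[C@@]1(O[Si](C)(C)C)CC=CC2=O
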